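| setting | violet | amber | flask |
|---|---|---|---|
| free monomer | 0.50 M | 0.34 M | 0.50 M |
| transfer agent | 0.15 M | 0.15 M | 0.150 M |
| initiator | 25 mM | 25 mM | 25 mM |
| impurity | 7.8 mM | 7.8 mM | 7.8 mM |
| remark | the very flask that is asked about, followed so far | run made earlier |  |
| time |  |  | 20 h |

- violet (time / h: monomer in chains / %, free monomer / %): 0.500: 73.9, 25.6; 1.33: 97.8, 5.2; 2.50: 98.6, 2.4; 4.00: 100.4, 2.0
- amber (time / h: monomer in chains / %, free monomer / %): 1.50: 95.3, 5.1; 4.00: 97.4, 1.6; 8.00: 99.5, 0.4; 20.0: 99.5, 0.1

(each reading ± 1 percentage point)

- the average divides the monomer in chains by the number of chains begun, living and dead together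
- what was read earlier has a scatter of 1 percentage point, one standard deviation
- the earlier runs do not show the number of chains; that part of a forecast is a guess

1. average number of monomer units in a chain (chains begun, living or dead) at 20 h
2. part of the free monomer that has reacted at 20 h

- I start from the small charge: the impurity in the violet flask, which is also the flask asked about, stands at 7.8 mM, a third of the initiator, and it is less than any other charge.
- I assume that in the first instants the impurity, the limiting reagent of this pair, destroys its equal amount of initiator, and that each remaining initiator begins one chain.
- Spare initiator in the flask is then 3.44%; I mean the charged initiator less the charged impurity, as a fraction of the free monomer charged. On that assumption the average chain length in this flask is the reacted part of the free monomer divided by this fraction.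
- Early in the violet run the free monomer falls fast: 25.6% remains at 0.500 h, a first-order pace that I read as 2.73 h⁻¹.
- In the middle of the violet run, from 1.33 h to 2.50 h, the pace reads 0.661 h⁻¹, which is slower. I read this fade as chains ceasing to grow, so I count the transfer agent as stopping chains, not beginning new ones.
- At the end of the violet run, 2.0% of the free monomer remains at 4.00 h, with a scatter of 1 percentage point. From this reading I commit to a reacted part of 98.0% at 20 h, and dividing by the spare initiator gives 28.5 units per chain.
- The forecast gives 2.9 units and 99.7% reacted, and it says “The chain count is not measured, so it is a guess.” My chain length is about ten times the forecast's.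
- The flask gives 28.8 units and 99.1% reacted.

    living end + transfer agent → dead chain (kL = 0.00160 L mol⁻¹ s⁻¹)
    initiator + impurity → spent initiator (k = 21.0 L mol⁻¹ s⁻¹)
    free monomer + living end → monomer in chains + living end, rate k3*[living end]*[free monomer] (k = 0.0610 L mol⁻¹ s⁻¹)
    free monomer + initiator → living end + monomer in chains (k = 0.0100 L mol⁻¹ s⁻¹)

- At 20.0 h the dead chains in the flask are 3.44% of the free monomer charged, level with the spare initiator. Dividing 99.1% by the spare initiator gives 28.8 units, and the flask's chain length is 9.93 times the forecast's, while the forecast's reacted part lies within its margin. The neighbour charged with 0.85 M of free monomer has a spare initiator of 2.02%; its 99.1% reacted, divided by that, gives 49.0 units, and that neighbour flask gives 49.0.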